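**Retrosynthetic overview**
- The target comes from a 5,8-dihydroxyflavone by methylation of both phenols and hydrogenolysis of two benzyl ethers (at O6 and O2').
- Key disconnection: bonds C8–C8a and C4a–C5. Ring A is annulated onto the unsubstituted C=C edge of a 2-aryl-4-pyranone (rings B and C) by a 5-sulfonyl-3,4-dialkoxybutenolide.
- Feature the plan rests on: ring A carries oxygen on all of C5–C8, with the C5 and C8 oxygens para to each other across the C6–C7 edge. Butenolide C2 and C5 become C5 and C8 with their oxygens; C3 (OBn) and C4 (OMe) become C6 and C7, so the single free 6-OH is marked from the start.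
- Donor: benzyloxyacetate of methyl glycolate, Dieckmann closure, O-methylation, C5 sulfenylation, oxidation. Acceptor: O-benzylated acetophenone, β-diketone, formylation and cyclodehydration.
- Ring order: ring B is bought, ring C (pyranone) is made next, ring A is closed last.

Key step: step 9

Assumption: compounds 6 and 7 are used as racemates and 14 as a stereoisomer mixture, because their sp3 centres all end as sp2 carbons of ring A; the target is achiral.

**Step 1**
Reactants: 1 benzyloxyacetyl chloride; 2 methyl glycolate
Product: 3 methyl 2-[(2-benzyloxyacetyl)oxy]acetate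
Conditions: pyridine, DMAP (cat.), CH2Cl2, 0 °C → rt
Reagents that add atoms: none
Why: Esterification of a primary alcohol with an acid chloride, pyridine taking up HCl; the methyl ester is not touched.

**Step 2**
Reactants: 3 methyl 2-[(2-benzyloxyacetyl)oxy]acetate
Product: 4 3-benzyloxy-4-hydroxyfuran-2(5H)-one
Conditions: LiN(SiMe3)2 (2.2 equiv), THF, −78 °C → rt; aq. HCl
Reagents that add atoms: none
Why: Dieckmann (intramolecular Claisen) condensation: the benzyloxyacetate enolate attacks the methyl ester to close the five-membered ring, and deprotonation of the acidic tetronic acid by the second equivalent of base drives the closure.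

**Step 3**
Reactants: 4 3-benzyloxy-4-hydroxyfuran-2(5H)-one
Product: 5 3-benzyloxy-4-methoxyfuran-2(5H)-one
Conditions: Me2SO4, K2CO3, acetone, reflux
Reagents that add atoms: dimethyl sulfate, COS(=O)(=O)OC
Why: Williamson-type O-methylation of the vinylogous acid; the hard electrophile should favour the C4 oxygen of the tetronate anion, C3 being fully substituted, and any 2-methoxyfuran-4-one isomer would be separated.

**Step 4**
Reactants: 5 3-benzyloxy-4-methoxyfuran-2(5H)-one
Product: 6 racemic 3-benzyloxy-4-methoxy-5-(phenylthio)furan-2(5H)-one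
Conditions: LiN(iPr)2 (LDA, 1.1 equiv), THF, −78 °C; cannulation into PhSO2SPh, THF, −78 °C; aq. HCl
Reagents that add atoms: S-phenyl benzenethiosulfonate, O=S(=O)(Sc1ccccc1)c1ccccc1
Why: Enolate sulfenylation: LDA removes a C5 proton of the 4-alkoxybutenolide to give a 2-oxidofuran that takes up PhS at C5, and inverse addition to the reactive thiosulfonate limits double sulfenylation; the new C5 centre forms racemic and is erased in step 9.

**Step 5**
Reactants: 6 racemic 3-benzyloxy-4-methoxy-5-(phenylthio)furan-2(5H)-one
Product: 7 racemic 3-benzyloxy-4-methoxy-5-(phenylsulfonyl)furan-2(5H)-one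
Conditions: mCPBA (2.3 equiv), CH2Cl2, 0 °C → rt
Reagents that add atoms: 3-chloroperoxybenzoic acid (mCPBA), O=C(OO)c1cccc(Cl)c1
Why: Peracid oxidation of sulfide to sulfone; the push–pull C3=C4 bond conjugated to the lactone is too electron-poor to be epoxidised.

**Step 6**
Reactants: 8 1-(2-hydroxy-6-methoxyphenyl)ethanone; 9 benzyl bromide
Product: 10 1-(2-benzyloxy-6-methoxyphenyl)ethanone
Conditions: K2CO3, DMF, 60 °C
Reagents that add atoms: none
Why: Williamson ether synthesis on the phenoxide; K2CO3 in DMF overcomes the hydrogen bond to the ketone.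

**Step 7**
Reactants: 10 1-(2-benzyloxy-6-methoxyphenyl)ethanone
Product: 11 1-(2-benzyloxy-6-methoxyphenyl)butane-1,3-dione
Conditions: NaH, EtOAc, THF, reflux; aq. HCl
Reagents that add atoms: ethyl acetate, CCOC(C)=O
Why: Crossed Claisen condensation of the methyl ketone enolate with ethyl acetate, driven by deprotonation of the β-diketone formed.

**Step 8**
Reactants: 11 1-(2-benzyloxy-6-methoxyphenyl)butane-1,3-dione
Product: 13 2-(2-benzyloxy-6-methoxyphenyl)-4H-pyran-4-one, via formyl diketone 12 (not isolated)
Conditions: LiN(iPr)2 (LDA, 2.5 equiv), THF, −78 → 0 °C; HCO2Et, −78 °C → rt; aq. HCl; then TFA (cat.), CH2Cl2, rt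
Reagents that add atoms: ethyl formate, CCOC=O
Why: Claisen formylation of the β-diketone dianion at its terminal carbon (the more basic and more nucleophilic site), then acid-catalysed cyclodehydration of the 1,3,5-tricarbonyl compound to the 4-pyranone (enol oxygen of the aryl ketone onto the aldehyde, loss of water).

**Step 9**
Reactants: 7 racemic 3-benzyloxy-4-methoxy-5-(phenylsulfonyl)furan-2(5H)-one; 13 2-(2-benzyloxy-6-methoxyphenyl)-4H-pyran-4-one
Product: 15 6-benzyloxy-2-(2-benzyloxy-6-methoxyphenyl)-5,8-dihydroxy-7-methoxy-4H-chromen-4-one, via 4a,8a-dihydro trione 14 (not isolated)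
Conditions: LiOtBu (3 equiv), THF, −78 °C → rt (argon); degassed aq. HCl
Reagents that add atoms: none
Why: Proposed new method: LiOtBu removes the C5 proton of 7 to give a sulfonyl-stabilised 2-oxidofuran anion, which adds through C5 to the unsubstituted O-bearing CH of pyranone 13 (Michael addition, bond C8–C8a); the pyranone enolate then attacks the lactone carbonyl (Dieckmann-type acylation, bond C4a–C5), the former ring oxygen is released onto C8, phenylsulfinate is expelled to give trione 14, and double enolisation aromatises ring A to hydroquinone 15. The closest known reaction type is the Hauser–Kraus annulation of 3-(phenylsulfonyl)phthalide anions with enones and chromones; a monocyclic 3,4-dialkoxybutenolide donor and a 4-pyranone acceptor have not been used in these roles. Ring A closes by 6-exo-trig attack of the enolate carbon on the lactone C=O, through an oxygen-bridged bicyclic alkoxide, after the intermolecular Michael step. No stereocentre survives: C5 of racemic 7 and the transient C4a and C8a centres of 14 all become sp2 carbons on aromatisation. The step needs the donor to react through its sulfonyl-bearing C5 and not C3, and at the pyranone CH remote from the aryl group and not at C2. The first is secured because Michael addition is reversible and only the C5 adduct is drained by ring closure and sulfinate loss; the second because the twisted, di-ortho-substituted ring B shields C2, which would in any case become quaternary.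

**Step 10**
Reactants: 15 6-benzyloxy-2-(2-benzyloxy-6-methoxyphenyl)-5,8-dihydroxy-7-methoxy-4H-chromen-4-one
Product: 16 6-benzyloxy-2-(2-benzyloxy-6-methoxyphenyl)-5,7,8-trimethoxy-4H-chromen-4-one
Conditions: Me2SO4 (excess), K2CO3, acetone, reflux (argon)
Reagents that add atoms: dimethyl sulfate, COS(=O)(=O)OC
Why: Williamson O-methylation of both phenols; the chelated 5-OH needs excess reagent and long reflux, and anhydrous, oxygen-free conditions keep the hydroquinone from oxidising to the 5,8-quinone and the pyranone ring from opening (no Wessely–Moser-type exchange of the C6 and C7 ethers).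

**Step 11**
Reactants: 16 6-benzyloxy-2-(2-benzyloxy-6-methoxyphenyl)-5,7,8-trimethoxy-4H-chromen-4-one
Product: 17 6,2'-dihydroxy-5,7,8,6'-tetramethoxyflavone
Conditions: H2 (1 atm), Pd/C (10 wt % zerovalent palladium on carbon), EtOAc–MeOH, rt
Reagents that add atoms: none
Why: Catalytic hydrogenolysis of both benzyl aryl ethers; the methyl ethers and the chromone C2=C3 bond should not react at 1 atm and room temperature if the reaction is stopped after two equivalents of hydrogen.

**Compound list**
1 | benzyloxyacetyl chloride | O=C(Cl)COCc1ccccc1 | starting material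
2 | methyl glycolate | COC(=O)CO | starting material
3 | methyl 2-[(2-benzyloxyacetyl)oxy]acetate | COC(=O)COC(=O)COCc1ccccc1 | intermediate
4 | 3-benzyloxy-4-hydroxyfuran-2(5H)-one | O=C1OCC(O)=C1OCc1ccccc1 | intermediate
5 | 3-benzyloxy-4-methoxyfuran-2(5H)-one | COC1=C(OCc2ccccc2)C(=O)OC1 | intermediate
6 | racemic 3-benzyloxy-4-methoxy-5-(phenylthio)furan-2(5H)-one | COC1=C(OCc2ccccc2)C(=O)OC1Sc1ccccc1 | intermediate
7 | racemic 3-benzyloxy-4-methoxy-5-(phenylsulfonyl)furan-2(5H)-one | COC1=C(OCc2ccccc2)C(=O)OC1S(=O)(=O)c1ccccc1 | intermediate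
8 | 1-(2-hydroxy-6-methoxyphenyl)ethanone | CC(=O)c1c(O)cccc1OC | starting material
9 | benzyl bromide | BrCc1ccccc1 | starting material
10 | 1-(2-benzyloxy-6-methoxyphenyl)ethanone | CC(=O)c1c(OC)cccc1OCc1ccccc1 | intermediate
11 | 1-(2-benzyloxy-6-methoxyphenyl)butane-1,3-dione | CC(=O)CC(=O)c1c(OC)cccc1OCc1ccccc1 | intermediate
12 | 5-(2-benzyloxy-6-methoxyphenyl)-3,5-dioxopentanal (enol tautomers; not isolated) | O=CCC(=O)CC(=O)c1c(OC)cccc1OCc1ccccc1 | intermediate
13 | 2-(2-benzyloxy-6-methoxyphenyl)-4H-pyran-4-one | COc1cccc(OCc2ccccc2)c1-c1cc(=O)cco1 | intermediate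
14 | 6-benzyloxy-2-(2-benzyloxy-6-methoxyphenyl)-7-methoxy-4a,8a-dihydro-4H-chromene-4,5,8-trione (stereoisomer mixture; not isolated) | COc1cccc(OCc2ccccc2)c1C1=CC(=O)C2C(=O)C(OCc3ccccc3)=C(OC)C(=O)C2O1 | intermediate
15 | 6-benzyloxy-2-(2-benzyloxy-6-methoxyphenyl)-5,8-dihydroxy-7-methoxy-4H-chromen-4-one | COc1cccc(OCc2ccccc2)c1-c1cc(=O)c2c(O)c(OCc3ccccc3)c(OC)c(O)c2o1 | intermediate
16 | 6-benzyloxy-2-(2-benzyloxy-6-methoxyphenyl)-5,7,8-trimethoxy-4H-chromen-4-one | COc1cccc(OCc2ccccc2)c1-c1cc(=O)c2c(OC)c(OCc3ccccc3)c(OC)c(OC)c2o1 | intermediate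
17 | 6,2'-dihydroxy-5,7,8,6'-tetramethoxyflavone (6-hydroxy-2-(2-hydroxy-6-methoxyphenyl)-5,7,8-trimethoxy-4H-chromen-4-one) | COc1cccc(O)c1-c1cc(=O)c2c(OC)c(O)c(OC)c(OC)c2o1 | target

**Step count**
Total: 11 steps. Longest linear sequence: 8 steps (steps 1–5, then 9–11).

**Steps most likely to fail**

Step 9 (key annulation).
- What may go wrong: the lactone carbonyl of 7 is a vinylogous carbonate, so Dieckmann closure may be slower than retro-Michael reversal. The donor anion may add through C3. The Michael adduct may open the pyranone ring by E1cB loss of the ring oxygen. The hydroquinone may oxidise in air during work-up.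
- Fallback (known chemistry; sets out from 10, returns at 16): ring A is bought pre-oxygenated and ring C is closed last by a Baker–Venkataraman sequence. Haloform cleavage of 10 (NaOCl, NaOH, aq. dioxane; HCl) should give 2-benzyloxy-6-methoxybenzoic acid F1, which oxalyl chloride with DMF (cat.) converts into 2-benzyloxy-6-methoxybenzoyl chloride F2. Purchased 1-(2-hydroxy-3,4,6-trimethoxyphenyl)ethanone F3 is hydroxylated para to its phenol by Elbs persulfate oxidation (K2S2O8, aq. KOH). This passes through potassium 3-acetyl-4-hydroxy-2,5,6-trimethoxyphenyl sulfate F4, which aq. HCl hydrolyses to 1-(2,5-dihydroxy-3,4,6-trimethoxyphenyl)ethanone F5. The non-chelated 5-OH is benzylated selectively with 9 (1 equiv, K2CO3, acetone) to 1-(5-benzyloxy-2-hydroxy-3,4,6-trimethoxyphenyl)ethanone F6. Acylation of F6 with F2 (pyridine, DMAP) gives 2-acetyl-4-benzyloxy-3,5,6-trimethoxyphenyl 2-benzyloxy-6-methoxybenzoate F7. KOH in pyridine moves the aroyl group to carbon, giving 1-(5-benzyloxy-2-hydroxy-3,4,6-trimethoxyphenyl)-3-(2-benzyloxy-6-methoxyphenyl)propane-1,3-dione F8. p-TsOH in hot toluene cyclodehydrates F8 to 16, which continues with step 11.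

Step 8 (pyranone formation).
- What may go wrong: the tricarbonyl product quenches unreacted dianion so that formylation stalls, LDA is itself formylated, and the formyl diketone self-condenses before it cyclises.
- Fallback (sets out from 10, returns at 13, bypassing 11 and 12): the three-carbon unit is brought in already at the aldehyde oxidation level and masked. Claisen condensation of the lithium enolate of 10 (LiN(SiMe3)2, THF, −78 °C → rt) with methyl 3,3-dimethoxypropanoate should give 1-(2-benzyloxy-6-methoxyphenyl)-5,5-dimethoxypentane-1,3-dione F9. TFA in CH2Cl2 then closes F9 to 13 with loss of methanol.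

Step 4 (C5 sulfenylation).
- What may go wrong: proton exchange between the more acidic sulfenylated product and unreacted anion, giving double sulfenylation and recovered 5.
- Fallback (sets out from 5, returns at 7, bypassing 6): direct C-sulfonylation. 5 is deprotonated with LiN(iPr)2 (2.2 equiv, THF, −78 °C) and treated with benzenesulfonyl fluoride. The sulfone formed is deprotonated at once by the second equivalent of base and its anion does not react with the sulfonyl fluoride, so over-reaction is excluded and no oxidation step is needed.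

**Further compounds**
F1 | step 9 | 2-benzyloxy-6-methoxybenzoic acid | COc1cccc(OCc2ccccc2)c1C(=O)O
F2 | step 9 | 2-benzyloxy-6-methoxybenzoyl chloride | COc1cccc(OCc2ccccc2)c1C(=O)Cl
F3 | step 9 | 1-(2-hydroxy-3,4,6-trimethoxyphenyl)ethanone (purchased) | CC(=O)c1c(O)c(OC)c(OC)cc1OC
F4 | step 9 | potassium 3-acetyl-4-hydroxy-2,5,6-trimethoxyphenyl sulfate | CC(=O)c1c(O)c(OC)c(OC)c(OS(=O)(=O)[O-])c1OC.[K+]
F5 | step 9 | 1-(2,5-dihydroxy-3,4,6-trimethoxyphenyl)ethanone | CC(=O)c1c(O)c(OC)c(OC)c(O)c1OC
F6 | step 9 | 1-(5-benzyloxy-2-hydroxy-3,4,6-trimethoxyphenyl)ethanone | CC(=O)c1c(O)c(OC)c(OC)c(OCc2ccccc2)c1OC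
F7 | step 9 | 2-acetyl-4-benzyloxy-3,5,6-trimethoxyphenyl 2-benzyloxy-6-methoxybenzoate | CC(=O)c1c(OC(=O)c2c(OC)cccc2OCc2ccccc2)c(OC)c(OC)c(OCc2ccccc2)c1OC
F8 | step 9 | 1-(5-benzyloxy-2-hydroxy-3,4,6-trimethoxyphenyl)-3-(2-benzyloxy-6-methoxyphenyl)propane-1,3-dione | COc1cccc(OCc2ccccc2)c1C(=O)CC(=O)c1c(O)c(OC)c(OC)c(OCc2ccccc2)c1OC
F9 | step 8 | 1-(2-benzyloxy-6-methoxyphenyl)-5,5-dimethoxypentane-1,3-dione | COC(OC)CC(=O)CC(=O)c1c(OC)cccc1OCc1ccccc1
F0 | step 4 | none | none
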